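**Strategy.** Atoms are numbered along the target SMILES. Everything rests on cutting C13–C7, the single bond common to ring B (C7, C8, C9, C11, C12, C13) and to the two five-membered rings of the norbornane (ring C: C4, C5, C6, C7, C13; ring D: C6, C7, C13, C14, C15). Without it the molecule is a cyclohexene whose C6 and C13 are spanned by C7=C8–C9–C11–C12, so that the enone β-carbon C7 sits over alkene carbon C13. Hydrogen-atom transfer to C14 then lets the C13 radical add to C7, closing rings B, C and D and setting C13, C7 and C8. The precursor is bridged enone 19 (C6 anti to C9 across C7=C8; C15 silyl ether, C17 benzyl ether).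

Key step: step 14

Remark: atom labels C1 to O23 follow the order of the atoms in the target SMILES; compound 10 is taken as a catalogue chemical, and the lithium amides and Me2CuLi as preformed reagents.
Remark: C7 is carried as a dimethyl acetal (no epimerisable β-silyloxy aldehyde) and C17 as the axial (α) benzyl ether, so that bromide can be introduced by inversion before the C21 carbinol exists.

Step 1
Reactants: 1 4-isopropylcyclohexan-1-one
Product: 2 (S)-trimethyl[(4-isopropylcyclohex-1-en-1-yl)oxy]silane
Conditions: lithium (R,R)-bis(1-phenylethyl)amide, LiCl, Me3SiCl (internal quench), THF, −100 to −78 °C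
Reagents that add atoms: chlorotrimethylsilane C[Si](C)(C)Cl
Why: Enantioselective deprotonation of a prochiral 4-substituted cyclohexanone by a chiral lithium amide with in-situ silylation; the base distinguishes the two enantiotopic axial α-hydrogens, which should set C4 as S (the deprotonated carbon becomes C6).

Step 2
Reactants: 2 (S)-trimethyl[(4-isopropylcyclohex-1-en-1-yl)oxy]silane
Product: 3 (2R,4S)-2-(dimethoxymethyl)-4-isopropylcyclohexan-1-one
Conditions: HC(OMe)3, Me3SiOTf (5 mol%), CH2Cl2, −78 °C; then K2CO3, MeOH, 0 °C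
Reagents that add atoms: trimethyl orthoformate COC(OC)OC
Why: Mukaiyama-type addition of the enol silane to the dimethoxycarbenium ion puts C7 on C6 as an acetal, and base equilibration of the enolisable C6 centre should leave the diequatorial cis-2,4 ketone (C7 cis to isopropyl).

Step 3
Reactants: 3 (2R,4S)-2-(dimethoxymethyl)-4-isopropylcyclohexan-1-one
Product: 5 (4S,6R)-6-(dimethoxymethyl)-4-isopropylcyclohex-2-en-1-one, via silyl enol ether 4 (not isolated)
Conditions: LiN(i-Pr)2, Me3SiCl, THF, −78 °C; then Pd(OAc)2 (10 mol%), O2, DMSO, rt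
Reagents that add atoms: none
Why: Kinetic deprotonation at the unsubstituted α-methylene C14 and Saegusa–Ito oxidation of the enol silane introduce C13=C14 without touching C6.

Step 4
Reactants: 5 (4S,6R)-6-(dimethoxymethyl)-4-isopropylcyclohex-2-en-1-one
Product: 7 (4S,6R)-6-(dimethoxymethyl)-4-isopropyl-3-vinylcyclohex-2-en-1-one, via silyl enol ether 6 (not isolated)
Conditions: CH2=CHMgBr, CuBr·SMe2 (10 mol%), Me3SiCl, THF, −78 °C; then Pd(OAc)2 (10 mol%), O2, DMSO, rt
Reagents that add atoms: vinylmagnesium bromide C=C[Mg]Br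
Why: Copper-catalysed conjugate addition of the vinyl Grignard reagent to C13 with silyl trapping, then a second Saegusa–Ito oxidation, attaches C12 and C11 and restores C13=C14 (the transient C13 centre is erased).

Step 5
Reactants: 7 (4S,6R)-6-(dimethoxymethyl)-4-isopropyl-3-vinylcyclohex-2-en-1-one
Product: 8 (1R,4S,6S)-6-(dimethoxymethyl)-4-isopropyl-3-vinylcyclohex-2-en-1-ol
Conditions: LiBH(s-Bu)3, THF, −78 °C; then H2O
Reagents that add atoms: none
Why: 1,2-Reduction of the β,β-disubstituted enone by a bulky trialkylborohydride from the equatorial direction, away from the substituents on C6 and C4, should give the axial C15 alcohol cis to both (as in reductions of 6-alkylcyclohex-2-enones with this reagent).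

Step 6
Reactants: 8 (1R,4S,6S)-6-(dimethoxymethyl)-4-isopropyl-3-vinylcyclohex-2-en-1-ol
Product: 9 tert-butyldimethylsilyl ether of 8 (all-cis diene acetal)
Conditions: t-BuMe2SiCl, imidazole, DMAP (cat.), DMF, 35 °C
Reagents that add atoms: tert-butyldimethylsilyl chloride CC(C)(C)[Si](C)(C)Cl
Why: Silylation of the secondary allylic alcohol with a silyl chloride and imidazole, conditions that leave the dimethyl acetal intact.

Step 7
Reactants: 10 1,4-dioxaspiro[4.5]dec-6-en-8-one
Product: 11 7-iodo-1,4-dioxaspiro[4.5]dec-6-en-8-one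
Conditions: I2, pyridine, CH2Cl2, 0 °C to rt
Reagents that add atoms: iodine II
Why: α-Iodination of a cyclic enone (conjugate addition of pyridine, iodination of the enolate, elimination) places iodine on the future C9.

Step 8
Reactants: 11 7-iodo-1,4-dioxaspiro[4.5]dec-6-en-8-one
Product: 12 (R)-7-iodo-1,4-dioxaspiro[4.5]dec-6-en-8-ol
Conditions: (S)-2-methyl-CBS-oxazaborolidine (10 mol%), BH3·SMe2, THF, −20 °C; MeOH quench
Reagents that add atoms: none
Why: Corey–Bakshi–Shibata reduction, in which the iodoalkenyl side acts as the large group, should deliver the R carbinol, that is C17 with oxygen on the α face.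

Step 9
Reactants: 12 (R)-7-iodo-1,4-dioxaspiro[4.5]dec-6-en-8-ol
Product: 13 (R)-8-(benzyloxy)-7-iodo-1,4-dioxaspiro[4.5]dec-6-ene
Conditions: NaH, BnBr, Bu4NI (cat.), THF, 0 °C to rt
Reagents that add atoms: benzyl bromide BrCc1ccccc1
Why: Williamson ether synthesis on the sodium alkoxide.

Step 10
Reactants: 13 (R)-8-(benzyloxy)-7-iodo-1,4-dioxaspiro[4.5]dec-6-ene
Product: 14 (R)-4-(benzyloxy)-3-iodocyclohex-2-en-1-one
Conditions: 1 M HCl, THF, rt
Reagents that add atoms: water O
Why: Acid hydrolysis of the allylic dioxolane unveils the C21 ketone in conjugation with C8=C9 and so gives a β-iodo enone.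

Step 11
Reactants: 9 tert-butyldimethylsilyl ether of 8; 14 (R)-4-(benzyloxy)-3-iodocyclohex-2-en-1-one
Product: 16 coupled enone (ring-A enone C21=O/C8=C9 with C17 benzyloxy joined through C11–C12 to C13 of the cyclohexene), via alkylborane 15 (not isolated)
Conditions: 9-BBN, THF, 0 °C to rt; then 14, Pd(dppf)Cl2 (5 mol%), AsPh3, Cs2CO3, DMF/H2O, rt
Reagents that add atoms: none
Why: Hydroboration of the terminal vinyl group puts boron on C11 and B-alkyl Suzuki–Miyaura coupling with the β-iodo enone forms C11–C9.

Step 12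
Reactants: 16 coupled enone
Product: 17 enol silane (C9 quaternary with methyl trans to the C17 benzyloxy group; C21 trimethylsilyloxy, C8=C21)
Conditions: Me2CuLi, Me3SiCl, THF, −78 to −40 °C; Et3N, pentane work-up
Reagents that add atoms: lithium dimethylcuprate [Li+].C[Cu-]C; chlorotrimethylsilane C[Si](C)(C)Cl
Why: Cuprate conjugate addition anti to the C17 benzyloxy group creates quaternary C9 with methyl trans to oxygen, and silyl trapping fixes the enolate as C8=C21, the only regiochemistry the ring closure can use.

Step 13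
Reactants: 17 enol silane
Product: 19 bridged enone (key-step precursor; C6 cis to C21 and anti to C9 across C7=C8; C13=C14; C15 silyl ether; C17 benzyl ether), via β-methoxy ketone 18 (not isolated)
Conditions: Me3SiOTf (20 mol%), CH2Cl2 (1 mM), −78 °C; then DBU, −78 to 40 °C
Reagents that add atoms: none
Why: Intramolecular Mukaiyama-type addition of the regiodefined enol silane to the oxocarbenium ion from the C7 acetal closes the nine-membered ring at C8–C7, and E1cB loss of methanol should put C6 on the carbonyl side because the C9 methyl group lies in the enone plane on the other side.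

Step 14
Reactants: 19 bridged enone
Product: 20 tetracyclic ketone (C13–C7 bonded; C21 ketone; C15 silyl ether; C17 axial benzyloxy)
Conditions: Fe(acac)3 (0.3 equiv), PhSiH3 (2.5 equiv), EtOH/HOCH2CH2OH, N2, 40 °C
Reagents that add atoms: none
Why: The trivalent iron hydride formed from Fe(acac)3 and PhSiH3 transfers a hydrogen atom to C14 of the electron-rich trisubstituted C13=C14 bond, the tertiary C13 radical adds across the ring to the enone β-carbon C7, and the C8 radical is reduced to the iron enolate and protonated by the alcohol. The closest known reaction type is the metal-hydride hydrogen-atom-transfer reductive coupling of an unactivated alkene with an enone (radical conjugate addition), used here within one ring system. One bond closes three rings: ring C (C4, C5, C6, C7, C13) and ring D (C6, C7, C13, C14, C15) each by 5-exo-trig attack and ring B (C7, C8, C9, C11, C12, C13) by 6-endo-trig attack, all transannular in the nine-membered ring. C13 is fixed because C7 hangs from C6 on one face of the cyclohexene; C7 is fixed by a chair-like ring B in which C11 stands perpendicular to the enone plane on the face dictated by C9, so that C8 lies over the C14–C15 bridge and away from the exo isopropyl group on C4; C8 is set by protonation to the trans-fused A/B ketone, which is also the thermodynamic epimer of this enolisable centre. The step needs hydrogen-atom transfer to the alkene and not to the electron-poor enone (polarity matching) and ring closure faster than reduction of the C13 radical, which the C13/C7 contact enforced by the ring-trans enone and the five-atom bridge should secure.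

Step 15
Reactants: 20 tetracyclic ketone
Product: 21 hydroxy ketone (C17 axial alcohol)
Conditions: H2 (1 atm), Pd(OH)2/C, EtOAc, rt
Reagents that add atoms: none
Why: Hydrogenolysis of the benzyl ether; no alkene remains, and the ketone and silyl ether are inert.

Step 16
Reactants: 21 hydroxy ketone
Product: 22 bromo ketone (C17 equatorial bromide)
Conditions: CBr4, P(n-C8H17)3, PhMe, 70 °C
Reagents that add atoms: tetrabromomethane BrC(Br)(Br)Br
Why: Appel reaction: bromide displaces the axial alkoxyphosphonium group with inversion to give the equatorial C17 bromide, the trialkylphosphine variant being suited to neopentylic secondary carbinols.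

Step 17
Reactants: 22 bromo ketone
Product: 23 C15 tert-butyldimethylsilyl ether of the target
Conditions: MeMgBr, CeCl3, THF, −78 °C; then H2O
Reagents that add atoms: methylmagnesium bromide C[Mg]Br
Why: Organocerium 1,2-addition without enolisation; attack along the equatorial direction, away from the 1,3-diaxial C10 methyl group, should give the axial C21 hydroxyl and equatorial methyl.

Step 18
Reactants: 23 C15 tert-butyldimethylsilyl ether of the target
Product: 24 CNP0317598.2
Conditions: HF·pyridine, THF, 0 °C to rt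
Reagents that add atoms: none
Why: Fluoride cleavage of the silyl ether under non-basic conditions, which avoids base-induced loss of HBr.

**Compound list**

1 | 4-isopropylcyclohexan-1-one | CC(C)C1CCC(=O)CC1 | starting material
2 | (S)-trimethyl[(4-isopropylcyclohex-1-en-1-yl)oxy]silane | CC(C)[C@@H]1CC=C(O[Si](C)(C)C)CC1 | intermediate
3 | (2R,4S)-2-(dimethoxymethyl)-4-isopropylcyclohexan-1-one | CC(C)[C@@H]1C[C@H](C(OC)OC)C(=O)CC1 | intermediate
4 | trimethylsilyl enol ether of 3 toward C14 | CC(C)[C@@H]1C[C@H](C(OC)OC)C(O[Si](C)(C)C)=CC1 | intermediate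
5 | (4S,6R)-6-(dimethoxymethyl)-4-isopropylcyclohex-2-en-1-one | CC(C)[C@@H]1C[C@H](C(OC)OC)C(=O)C=C1 | intermediate
6 | trimethylsilyl enol ether of the vinyl adduct of 5 (vinyl trans to isopropyl) | CC(C)[C@@H]1C[C@H](C(OC)OC)C(O[Si](C)(C)C)=C[C@H]1C=C | intermediate
7 | (4S,6R)-6-(dimethoxymethyl)-4-isopropyl-3-vinylcyclohex-2-en-1-one | CC(C)[C@@H]1C[C@H](C(OC)OC)C(=O)C=C1C=C | intermediate
8 | (1R,4S,6S)-6-(dimethoxymethyl)-4-isopropyl-3-vinylcyclohex-2-en-1-ol (all-cis) | CC(C)[C@@H]1C[C@H](C(OC)OC)[C@H](O)C=C1C=C | intermediate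
9 | tert-butyldimethylsilyl ether of 8 | CC(C)[C@@H]1C[C@H](C(OC)OC)[C@H](O[Si](C)(C)C(C)(C)C)C=C1C=C | intermediate
10 | 1,4-dioxaspiro[4.5]dec-6-en-8-one | O=C1C=CC2(CC1)OCCO2 | starting material
11 | 7-iodo-1,4-dioxaspiro[4.5]dec-6-en-8-one | O=C1C(I)=CC2(CC1)OCCO2 | intermediate
12 | (R)-7-iodo-1,4-dioxaspiro[4.5]dec-6-en-8-ol | O[C@@H]1CCC2(OCCO2)C=C1I | intermediate
13 | (R)-8-(benzyloxy)-7-iodo-1,4-dioxaspiro[4.5]dec-6-ene | c1ccccc1CO[C@@H]2CCC3(OCCO3)C=C2I | intermediate
14 | (R)-4-(benzyloxy)-3-iodocyclohex-2-en-1-one | O=C1CC[C@@H](OCc2ccccc2)C(I)=C1 | intermediate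
15 | B-alkyl-9-BBN from 9 (boron on C11) | CC(C)[C@@H]1C[C@H](C(OC)OC)[C@H](O[Si](C)(C)C(C)(C)C)C=C1CCB2C3CCCC2CCC3 | intermediate
16 | coupled enone (C11–C9 bond; C21=O, C8=C9, C17 benzyloxy) | CC(C)[C@@H]1C[C@H](C(OC)OC)[C@H](O[Si](C)(C)C(C)(C)C)C=C1CCC2=CC(=O)CC[C@H]2OCc3ccccc3 | intermediate
17 | enol silane (C9 methyl trans to C17 benzyloxy; C8=C21 trimethylsilyl enol ether) | CC(C)[C@@H]1C[C@H](C(OC)OC)[C@H](O[Si](C)(C)C(C)(C)C)C=C1CC[C@@]2(C)C=C(O[Si](C)(C)C)CC[C@H]2OCc3ccccc3 | intermediate
18 | β-methoxy ketone, nine-membered ring closed at C8–C7 (C7/C8 epimers) | CC(C)[C@@H]1C[C@@H]2C(OC)C4[C@](C)(CCC1=C[C@H]2O[Si](C)(C)C(C)(C)C)[C@H](OCc5ccccc5)CCC4=O | intermediate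
19 | bridged enone, key-step precursor (C6 cis to C21, anti to C9) | CC(C)[C@@H]1C[C@@H]2/C=C4/[C@](C)(CCC1=C[C@H]2O[Si](C)(C)C(C)(C)C)[C@H](OCc5ccccc5)CCC4=O | intermediate
20 | tetracyclic C21 ketone, C15 silyl ether, C17 axial benzyl ether | CC(C)[C@@H]1C[C@@H]2[C@H]3[C@H]4[C@](C)(CC[C@@]31C[C@H]2O[Si](C)(C)C(C)(C)C)[C@H](OCc5ccccc5)CCC4=O | intermediate
21 | hydroxy ketone (C17 axial alcohol) | CC(C)[C@@H]1C[C@@H]2[C@H]3[C@H]4[C@](C)(CC[C@@]31C[C@H]2O[Si](C)(C)C(C)(C)C)[C@H](O)CCC4=O | intermediate
22 | bromo ketone (C17 equatorial bromide) | CC(C)[C@@H]1C[C@@H]2[C@H]3[C@H]4[C@](C)(CC[C@@]31C[C@H]2O[Si](C)(C)C(C)(C)C)[C@@H](Br)CCC4=O | intermediate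
23 | C15 tert-butyldimethylsilyl ether of the target | CC(C)[C@@H]1C[C@@H]2[C@H]3[C@H]4[C@](C)(CC[C@@]31C[C@H]2O[Si](C)(C)C(C)(C)C)[C@@H](Br)CC[C@@]4(C)O | intermediate
24 | CNP0317598.2 | CC(C)[C@@H]1C[C@@H]2[C@H]3[C@H]4[C@](C)(CC[C@@]31C[C@H]2O)[C@@H](Br)CC[C@@]4(C)O | target

**Count and risks**

Total: 18 steps. Longest linear sequence: 14 steps (steps 1 to 6, then 11 to 18).

Steps most likely to fail:

Step 14. The tertiary C13 radical may take up a second hydrogen atom before it reaches C7 (net hydrogenation of C13=C14), or hydrogen-atom transfer may go to the enone. The fallback sets out from 19 and generates the same radical with no hydride source present. Cobalt-catalysed Markovnikov hydration (Co(acac)2, PhSiH3, O2) should give the tertiary alcohol F1. Acylation with methyl chlorooxoacetate gives the methyl oxalate F2, and one equivalent of CsOH gives the cesium oxalate F3. Visible-light photoredox decarboxylation ([Ir(dF(CF3)ppy)2(dtbbpy)]PF6, blue light, DME/DMF, H2O) releases the C13 radical, which then adds to C7; the route is rejoined at 20.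

Step 13. The oxocarbenium ion at C7 may be captured by a second molecule, or lose a proton to an enol ether, before the hindered C8 reaches it. The fallback sets out from 17. N-Bromosuccinimide converts the enol silane into the α-bromo ketone F4, LiBF4 in wet MeCN unmasks the aldehyde F5, and SmI2 (THF, −78 °C, high dilution) closes the ring by a Reformatsky-type samarium enolate aldol addition to the β-hydroxy ketone F6. Mesylation and elimination with DBU return to 19.

Step 16. The activated axial oxygen may be lost by elimination toward C19, or substitution at this neopentylic carbon may stall at the alkoxyphosphonium stage. The fallback sets out from 21: Tf2O and 2,6-lutidine at −78 °C give the triflate F7, which is displaced by Bu4NBr in toluene with inversion, returning to 22.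

**Further compounds**

F1 | step 14 | tertiary alcohol (C13 hydroxyl, C14 methylene; either C13 epimer) | CC(C)[C@@H]1C[C@@H]2/C=C4/[C@](C)(CCC1(O)C[C@H]2O[Si](C)(C)C(C)(C)C)[C@H](OCc5ccccc5)CCC4=O
F2 | step 14 | methyl oxalate of F1 | CC(C)[C@@H]1C[C@@H]2/C=C4/[C@](C)(CCC1(OC(=O)C(=O)OC)C[C@H]2O[Si](C)(C)C(C)(C)C)[C@H](OCc5ccccc5)CCC4=O
F3 | step 14 | cesium oxalate of F1 | CC(C)[C@@H]1C[C@@H]2/C=C4/[C@](C)(CCC1(OC(=O)C(=O)[O-])C[C@H]2O[Si](C)(C)C(C)(C)C)[C@H](OCc5ccccc5)CCC4=O.[Cs+]
F4 | step 13 | α-bromo ketone (bromine on C8, acetal intact) | CC(C)[C@@H]1C[C@H](C(OC)OC)[C@H](O[Si](C)(C)C(C)(C)C)C=C1CC[C@@]2(C)C(Br)C(=O)CC[C@H]2OCc3ccccc3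
F5 | step 13 | aldehyde (C7 formyl, bromine on C8) | CC(C)[C@@H]1C[C@H](C=O)[C@H](O[Si](C)(C)C(C)(C)C)C=C1CC[C@@]2(C)C(Br)C(=O)CC[C@H]2OCc3ccccc3
F6 | step 13 | β-hydroxy ketone, nine-membered ring closed at C8–C7 | CC(C)[C@@H]1C[C@@H]2C(O)C4[C@](C)(CCC1=C[C@H]2O[Si](C)(C)C(C)(C)C)[C@H](OCc5ccccc5)CCC4=O
F7 | step 16 | C17 axial triflate | CC(C)[C@@H]1C[C@@H]2[C@H]3[C@H]4[C@](C)(CC[C@@]31C[C@H]2O[Si](C)(C)C(C)(C)C)[C@H](OS(=O)(=O)C(F)(F)F)CCC4=O
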